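**Assumption:** the target SMILES contains no stereocentre (the molecule is achiral), so there is no configuration to set. The only stereo-element in the route is the E-enaminone 10, which is consumed on ring closure.

## Retrosynthetic overview

1. Coloratanin A ⇐ tris-MOM isoflavone 16 by non-protic removal of three aryl MOM ethers.
2. Key disconnection: the C3–C1′ bond and the pyranone ring of 16 are made together, by addition of a B-ring aryl radical to the α-carbon of o-hydroxyaryl enaminone 10, then oxidation to the iminium and O-cyclisation with loss of Me2NH.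
3. Enaminone 10 ⇐ resorcinol: prenyl placed between two OMOM groups by directed lithiation; the third oxygen (future O1) by Ir C–H borylation/oxidation; the acetyl by ortho-bromination, Br/Li exchange and a Weinreb amide; then DMF-DMA. Only the oxygen next to the ring C–H is free, so closure can only give the 6-prenyl isomer.
4. Aryl iodide 15 ⇐ 2-iodophenol: B-alkyl Suzuki coupling with 2-methylbut-3-en-2-ol, para-iodination, MOM protection.
5. Ring order: the A and B benzene rings are carried in from resorcinol and 2-iodophenol; the only ring constructed is the pyranone C ring, in the key step.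

## Route

**Step 1**
Reactants: 1, resorcinol
Product: 2, 1,3-bis(methoxymethoxy)benzene
Conditions: NaH (2.4 equiv), MOMCl (2.4 equiv), DMF, 0 °C → rt
Reagents that add atoms: chloromethyl methyl ether, COCCl
Why: Standard phenoxide O-alkylation (acetal protection); the OMOM groups also serve as the directing groups for step 2.

**Step 2**
Reactants: 2; 3, prenyl bromide (1-bromo-3-methylbut-2-ene)
Product: 4, 1,3-bis(methoxymethoxy)-2-(3-methylbut-2-en-1-yl)benzene
Conditions: n-BuLi (1.1 equiv), THF, 0 °C → rt, 1 h; then CuI (0.5 equiv), 3 (1.3 equiv), −78 °C → rt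
Reagents that add atoms: none (prenyl unit comes from reactant 3)
Why: Directed ortho-metalation occurs at C2, between the two OMOM groups; the aryl copper species is allylated at the primary carbon (SN2) to give the linear prenyl group.

**Step 3**
Reactants: 4
Product: 5, 3,5-bis(methoxymethoxy)-4-(3-methylbut-2-en-1-yl)phenol
Conditions: [Ir(OMe)(cod)]2 (1.5 mol%), dtbpy (3 mol%), B2pin2 (1.0 equiv), THF, 80 °C; then 30% H2O2, aq NaOH, 0 °C (one pot)
Reagents that add atoms: hydrogen peroxide, OO (oxygen of the new OH)
Why: Sterically controlled Ir-catalysed C–H borylation takes the only C–H with no ortho substituent (C5, meta to both OMOM groups), and alkaline peroxide oxidises the ArBpin to the phenol without touching the unactivated trisubstituted alkene.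

**Step 4**
Reactants: 5
Product: 6, 2-bromo-3,5-bis(methoxymethoxy)-4-(3-methylbut-2-en-1-yl)phenol
Conditions: NBS (1.0 equiv), i-Pr2NH (10 mol%), CH2Cl2, −78 → −40 °C
Reagents that add atoms: N-bromosuccinimide, O=C1CCC(=O)N1Br
Why: Amine-catalysed ortho-selective electrophilic bromination of a phenol; the para position is blocked and the two ortho positions are equivalent, and the phloroglucinol-type ring reacts far faster than the prenyl alkene at low temperature.

**Step 5**
Reactants: 6; 7, N-methoxy-N-methylacetamide
Product: 8, 1-[6-hydroxy-2,4-bis(methoxymethoxy)-3-(3-methylbut-2-en-1-yl)phenyl]ethan-1-one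
Conditions: NaH (1.05 equiv), THF, 0 °C; t-BuLi (2.1 equiv), −78 °C; then 7 (1.5 equiv), −78 → 0 °C; aq NH4Cl
Reagents that add atoms: none (acetyl comes from reactant 7)
Why: Bromine–lithium exchange on the sodium phenoxide gives the ortho-metalated species, which undergoes Weinreb ketone synthesis; the stable tetrahedral chelate prevents over-addition.

**Step 6**
Reactants: 8; 9, N,N-dimethylformamide dimethyl acetal
Product: 10, (E)-3-(dimethylamino)-1-[6-hydroxy-2,4-bis(methoxymethoxy)-3-(3-methylbut-2-en-1-yl)phenyl]prop-2-en-1-one
Conditions: 9 (3 equiv), toluene, 90 °C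
Reagents that add atoms: none (the CH–NMe2 unit comes from reactant 9)
Why: Standard enaminone condensation of an o-hydroxyacetophenone with DMF-DMA; the hydrogen-bonded ortho OH is not methylated and the E isomer is formed.

**Step 7**
Reactants: 11, 2-iodophenol; 12, 2-methylbut-3-en-2-ol
Product: 13, 2-(3-hydroxy-3-methylbutyl)phenol
Conditions: 12 (1.3 equiv), 9-BBN (2.7 equiv), THF, 0 °C → rt; then 11 (1.0 equiv), Pd(dppf)Cl2 (3 mol%), 3 M aq K3PO4, THF/DMF, 60 °C; NaOH/H2O2 work-up
Reagents that add atoms: none (side chain comes from reactant 12)
Why: Anti-Markovnikov hydroboration followed by B-alkyl Suzuki–Miyaura coupling gives the ArCH2CH2C(Me)2OH chain directly; the extra 9-BBN caps the tertiary OH as a borinate that is hydrolysed on work-up.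

**Step 8**
Reactants: 13
Product: 14, 2-(3-hydroxy-3-methylbutyl)-4-iodophenol
Conditions: NaI (1.0 equiv), NaOH (1.0 equiv), aq NaOCl (1.0 equiv, slow addition), MeOH, 0 °C
Reagents that add atoms: sodium iodide, [Na+].[I-]
Why: Electrophilic iodination of the phenoxide with in-situ hypoiodite is para-selective for 2-alkylphenols; the tertiary alcohol is inert.

**Step 9**
Reactants: 14
Product: 15, 4-[5-iodo-2-(methoxymethoxy)phenyl]-2-methylbutan-2-ol
Conditions: MOMCl (1.2 equiv), K2CO3 (2 equiv), acetone, 0 °C → rt
Reagents that add atoms: chloromethyl methyl ether, COCCl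
Why: Chemoselective O-alkylation of the phenoxide; under carbonate conditions the hindered tertiary alcohol is not alkylated.

**Step 10 (key step)**
Reactants: 10; 15 (2.0 equiv)
Product: 16, 3-[3-(3-hydroxy-3-methylbutyl)-4-(methoxymethoxy)phenyl]-5,7-bis(methoxymethoxy)-6-(3-methylbut-2-en-1-yl)-4H-chromen-4-one
Conditions: 10-phenylphenothiazine (10 mol%), K2HPO4 (2 equiv), degassed MeCN (0.2 M in 10), 390 nm LEDs, rt; then SiO2 / cat. AcOH to complete loss of Me2NH
Reagents that add atoms: none
Why: Proposed new method: excited 10-phenylphenothiazine (E* ≈ −2.1 V vs SCE) cleaves the C–I bond of 15 by dissociative electron transfer to give the aryl radical, which adds to the nucleophilic α-carbon of the push–pull enaminone to form an α-amino radical; this is oxidised to the iminium by the phenothiazine radical cation (or propagates a chain by iodine-atom abstraction from 15, as α-aminoalkyl radicals are known to do), and the only free ortho OH closes onto the iminium and Me2NH·HI is lost to give the 3-arylchromone. The closest known reaction type is the visible-light aryl-radical arylation/annulation of o-hydroxyaryl enaminones with arenediazonium salts (radical–polar crossover, Meerwein-type arylation).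

**Step 11**
Reactants: 16
Product: 17, Coloratanin A, 5,7-dihydroxy-3-[4-hydroxy-3-(3-hydroxy-3-methylbutyl)phenyl]-6-(3-methylbut-2-en-1-yl)-4H-chromen-4-one
Conditions: TMSOTf (8 equiv), 2,2′-bipyridyl (12 equiv), CH2Cl2, 0 °C → rt; then H2O/THF, rt; brief K2CO3/MeOH to cleave the tertiary O-TMS ether
Reagents that add atoms: none
Why: Silyl triflate/bipyridyl cleavage of aryl MOM ethers proceeds via aryl silyl ethers that hydrolyse on aqueous work-up; this avoids the protic acid that would cyclise the prenyl group or the tertiary alcohol onto a neighbouring phenol to give a 2,2-dimethylchroman.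

## Compound list

1 | resorcinol | Oc1cccc(O)c1 | starting material
2 | 1,3-bis(methoxymethoxy)benzene | COCOc1cccc(OCOC)c1 | intermediate
3 | prenyl bromide | CC(C)=CCBr | starting material
4 | 1,3-bis(methoxymethoxy)-2-(3-methylbut-2-en-1-yl)benzene | COCOc1cccc(OCOC)c1CC=C(C)C | intermediate
5 | 3,5-bis(methoxymethoxy)-4-(3-methylbut-2-en-1-yl)phenol | COCOc1cc(O)cc(OCOC)c1CC=C(C)C | intermediate
6 | 2-bromo-3,5-bis(methoxymethoxy)-4-(3-methylbut-2-en-1-yl)phenol | COCOc1cc(O)c(Br)c(OCOC)c1CC=C(C)C | intermediate
7 | N-methoxy-N-methylacetamide | CC(=O)N(C)OC | starting material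
8 | 1-[6-hydroxy-2,4-bis(methoxymethoxy)-3-(3-methylbut-2-en-1-yl)phenyl]ethan-1-one | CC(=O)c1c(O)cc(OCOC)c(CC=C(C)C)c1OCOC | intermediate
9 | N,N-dimethylformamide dimethyl acetal | COC(OC)N(C)C | starting material
10 | (E)-3-(dimethylamino)-1-[6-hydroxy-2,4-bis(methoxymethoxy)-3-(3-methylbut-2-en-1-yl)phenyl]prop-2-en-1-one | CN(C)/C=C/C(=O)c1c(O)cc(OCOC)c(CC=C(C)C)c1OCOC | intermediate
11 | 2-iodophenol | Oc1ccccc1I | starting material
12 | 2-methylbut-3-en-2-ol | C=CC(C)(C)O | starting material
13 | 2-(3-hydroxy-3-methylbutyl)phenol | CC(C)(O)CCc1ccccc1O | intermediate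
14 | 2-(3-hydroxy-3-methylbutyl)-4-iodophenol | CC(C)(O)CCc1cc(I)ccc1O | intermediate
15 | 4-[5-iodo-2-(methoxymethoxy)phenyl]-2-methylbutan-2-ol | COCOc1ccc(I)cc1CCC(C)(C)O | intermediate
16 | 3-[3-(3-hydroxy-3-methylbutyl)-4-(methoxymethoxy)phenyl]-5,7-bis(methoxymethoxy)-6-(3-methylbut-2-en-1-yl)-4H-chromen-4-one | COCOc1ccc(cc1CCC(C)(C)O)-c1coc2cc(OCOC)c(CC=C(C)C)c(OCOC)c2c1=O | intermediate
17 | Coloratanin A | CC(C)=CCc1c(O)cc2occ(-c3ccc(O)c(CCC(C)(C)O)c3)c(=O)c2c1O | target

## Summary

**Total steps:** 11

**Longest linear sequence:** 8 (steps 1–6, 10, 11); the B-ring branch is 3 steps (7–9).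

**Three steps most likely to fail, with fallbacks:**

1. **Step 10** (electron-rich aryl iodide is hard to reduce; the enaminone competes for light; the aryl radical can be lost to H-abstraction). Fallback: change the radical source. Convert 15 to the aniline (CuI/L-proline, aq NH3), diazotise in situ (isoamyl nitrite, TsOH, MeCN, 0 °C), and run the eosin Y / green-light arylation–annulation with 10. This costs two steps but uses the established diazonium version of the reaction.
2. **Step 4** (NBS may attack the prenyl alkene or brominate twice). Fallback: drop the halogenation/exchange sequence. Protect 5 as its THP ether, use directed ortho-lithiation (s-BuLi/TMEDA, −78 °C) with quench by 7, then release the phenol selectively with PPTS/MeOH.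
3. **Step 11** (prenyl or tertiary-alcohol cyclisation onto a free phenol, or incomplete cleavage of the 7-O and 4′-O MOM groups). Fallback: change the protecting-group strategy. Use SEM ethers in steps 1 and 9 (SEM directs the step 2 lithiation equally well) and unmask at the end with fluoride (TBAF, DMPU, 60 °C), so that no Lewis or protic acid is needed.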